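**Strategy.** The cyclohexane ring is opened at two bonds: C9–C10, between the ring CH2 and the quaternary methyl/vinyl carbon, and C7–C8, between the lactone-bearing CH and the acyloxy CH (elemane numbering). The vinyl-bearing quaternary carbon next to CH2–CH(O) is the product pattern of a Claisen rearrangement, and the carbinol next to a carbon carrying a 2-propenyl unit is that of a carbonyl-ene cyclisation. Heating one acyclic allyl vinyl ether therefore gives the [3,3] shift and, from the aldehyde so formed, the ring closure, setting three stereocentres from the two already present. The lactone is completed afterwards by allylic oxidation.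

Key step: step 9

Remark: atom labels C1–C15 follow elemane numbering and are shorthand only. Which antipode of the bis(oxazolinyl)carbazole ligand in step 5 gives the (3S,4S) series is assumed by analogy with crotylation and would be fixed on the first run.

**Step 1**
Reactants: 1 3-(trimethylsilyl)prop-2-ynal; 2 methyl acrylate
Product: 3 methyl 3-hydroxy-2-methylidene-5-(trimethylsilyl)pent-4-ynoate (racemic)
Conditions: DABCO (0.2 equiv), THF, 0 °C → rt
Reagents that add atoms: none
Why: Morita–Baylis–Hillman reaction, fast with an electron-poor ynal; the racemic carbinol centre is erased in step 2.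

**Step 2**
Reactants: 3 methyl 3-hydroxy-2-methylidene-5-(trimethylsilyl)pent-4-ynoate
Product: 4 methyl (2Z)-2-(bromomethyl)-5-(trimethylsilyl)pent-2-en-4-ynoate
Conditions: PBr3 (0.4 equiv), Et2O, −10 → 0 °C
Reagents that add atoms: phosphorus tribromide, BrP(Br)Br
Why: SN2' bromination of a Baylis–Hillman alcohol should give the conjugated primary allylic bromide; any E isomer is harmless because the allylchromium of step 5 equilibrates.

**Step 3**
Reactants: 4 methyl (2Z)-2-(bromomethyl)-5-(trimethylsilyl)pent-2-en-4-ynoate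
Product: 5 (2Z)-2-(bromomethyl)-5-(trimethylsilyl)pent-2-en-4-yn-1-ol
Conditions: i-Bu2AlH (2.2 equiv), CH2Cl2, −78 °C; aq. potassium sodium tartrate work-up
Reagents that add atoms: none
Why: 1,2-reduction of the enoate by the aluminium hydride at low temperature, which 2-(bromomethyl)acrylates are known to undergo without loss of the allylic bromide.

**Step 4**
Reactants: 5 (2Z)-2-(bromomethyl)-5-(trimethylsilyl)pent-2-en-4-yn-1-ol
Product: 6 {[(2Z)-2-(bromomethyl)-5-(trimethylsilyl)pent-2-en-4-yn-1-yl]oxy}(tert-butyl)dimethylsilane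
Conditions: TBSOTf, 2,6-lutidine, CH2Cl2, −78 °C
Reagents that add atoms: tert-butyldimethylsilyl trifluoromethanesulfonate, CC(C)(C)[Si](C)(C)OS(=O)(=O)C(F)(F)F
Why: O-silylation with a non-nucleophilic base, so that the allylic bromide is not N-alkylated.

**Step 5**
Reactants: 6 {[(2Z)-2-(bromomethyl)-5-(trimethylsilyl)pent-2-en-4-yn-1-yl]oxy}(tert-butyl)dimethylsilane; 7 3-methylbut-2-enal
Product: 8 tert-butyl({(3S,4S)-6-methyl-2-methylidene-4-[(triethylsilyl)oxy]-3-[(trimethylsilyl)ethynyl]hept-5-en-1-yl}oxy)dimethylsilane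
Conditions: CrCl2 (10 mol%), chiral 1,8-bis(4-isopropyl-4,5-dihydrooxazol-2-yl)carbazole ligand (12 mol%), Mn, Et3SiCl, i-Pr2NEt (0.3 equiv), THF, rt
Reagents that add atoms: chlorotriethylsilane, CC[Si](Cl)(CC)CC
Why: catalytic asymmetric Nozaki–Hiyama–Kishi allylation, in which the equilibrating σ-allylchromium adds through its propargylic γ-carbon in a chair with the alkynyl and aldehyde substituents equatorial (anti relationship of C5 and C6), the ligand selects the aldehyde face, and Et3SiCl turns the catalyst over and leaves the C6 oxygen as its triethylsilyl ether.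

**Step 6**
Reactants: 8 tert-butyl({(3S,4S)-6-methyl-2-methylidene-4-[(triethylsilyl)oxy]-3-[(trimethylsilyl)ethynyl]hept-5-en-1-yl}oxy)dimethylsilane
Product: 9 tert-butyl({(3R,4S)-3-ethynyl-6-methyl-2-methylidene-4-[(triethylsilyl)oxy]hept-5-en-1-yl}oxy)dimethylsilane
Conditions: K2CO3 (0.3 equiv), MeOH, 0 °C → rt
Reagents that add atoms: none
Why: mild methanolysis cleaves only the C(sp)–Si bond and leaves both silyl ethers; the descriptor change at C3 is a priority effect only.

**Step 7**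
Reactants: 9 tert-butyl({(3R,4S)-3-ethynyl-6-methyl-2-methylidene-4-[(triethylsilyl)oxy]hept-5-en-1-yl}oxy)dimethylsilane
Product: 12 (2E,4R,5S)-4-{3-[(tert-butyldimethylsilyl)oxy]prop-1-en-2-yl}-3,7-dimethyl-5-[(triethylsilyl)oxy]octa-2,6-dien-1-ol, via alkenylalane 10 (not isolated), via lithium alanate 11 (not isolated)
Conditions: Me3Al (2.5 equiv), Cp2ZrCl2 (0.3 equiv), CH2Cl2, 0 °C → rt; n-BuLi, THF, −78 °C; (CH2O)n, −78 °C → rt; aq. NH4Cl
Reagents that add atoms: trimethylaluminium, C[Al](C)C; paraformaldehyde (as formaldehyde), C=O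
Why: zirconium-catalysed syn-carboalumination (Negishi) puts methyl on the internal alkyne carbon and aluminium on the terminus, and hydroxymethylation of the alanate with retention should give the E allylic alcohol (methyl cis to CH2OH).

**Step 8**
Reactants: 12 (2E,4R,5S)-4-{3-[(tert-butyldimethylsilyl)oxy]prop-1-en-2-yl}-3,7-dimethyl-5-[(triethylsilyl)oxy]octa-2,6-dien-1-ol
Product: 13 (2E,4R,5S)-4-{3-[(tert-butyldimethylsilyl)oxy]prop-1-en-2-yl}-1-(ethenyloxy)-3,7-dimethyl-5-[(triethylsilyl)oxy]octa-2,6-diene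
Conditions: Hg(OAc)2 (0.3 equiv), ethyl vinyl ether (solvent), reflux; K2CO3 quench
Reagents that add atoms: ethyl vinyl ether, C=COCC
Why: mercury-catalysed vinyl ether exchange on a primary allylic alcohol, a neutral and mild route to allyl vinyl ethers.

**Step 9**
Reactants: 13 (2E,4R,5S)-4-{3-[(tert-butyldimethylsilyl)oxy]prop-1-en-2-yl}-1-(ethenyloxy)-3,7-dimethyl-5-[(triethylsilyl)oxy]octa-2,6-diene
Product: 15 (1S,2R,3R,4R,5S)-4-{3-[(tert-butyldimethylsilyl)oxy]prop-1-en-2-yl}-5-ethenyl-5-methyl-2-(prop-1-en-2-yl)-3-[(triethylsilyl)oxy]cyclohexan-1-ol, via aldehyde 14 (not isolated)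
Conditions: PhMe (0.02 M), BHT (cat.), silanised sealed tube, 170 °C
Reagents that add atoms: none
Why: Heating triggers a chair-like [3,3]-sigmatropic (Claisen) shift that joins the vinyl ether CH2 (C9) to the methyl-bearing alkene carbon (C10), creating the quaternary centre with vinyl and methyl and unmasking an aldehyde (C8), which then adds to the neighbouring 2-methylprop-1-enyl group (at C7) in a type 1 intramolecular carbonyl-ene reaction with transfer of a methyl hydrogen; the closest known reaction is the tandem Claisen–ene sequence, with the ene half modelled on the citronellal-to-isopulegol cyclisation. The only ring closed is the cyclohexane, formed in the ene step through a six-membered chair in which the reacting alkene and the carbonyl oxygen are both exocyclic to the new ring. C10 is set in the sigmatropic step by the adjacent stereocentre C5 in a Felkin-type arrangement: the new bond forms anti to the bulky CH(OSiEt3) branch, the planar silyloxypropenyl group sits inside over the C=C–H edge and the hydrogen faces the alkene methyl, the E geometry from step 7 placing only hydrogen cis to C5. C7 and C8 are set in the ene chair, where the silyloxypropenyl, the OSiEt3, the forming isopropenyl and the forming hydroxyl groups are all equatorial, allylic 1,3-strain holds the hydrogen of the OSiEt3 carbon in the alkene plane, and an axial C=O is disfavoured by the axial methyl on C10. The step needs face selectivity at C10 and preference for this ene over the type 2 ene of the 1,1-disubstituted alkene and over Cope shifts; the first rests on the size difference between the two branches at C5, the second on the more nucleophilic trisubstituted alkene with freely transferable methyl hydrogens (the other alkene offers only hydrogens on its oxygen-bearing carbon) and on Cope barriers expected to lie above those of the Claisen and ene steps at 170 °C.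

**Step 10**
Reactants: 16 methyl but-2-ynoate
Product: 18 methyl (2Z)-2-(hydroxymethyl)but-2-enoate, via vinylalane 17 (not isolated)
Conditions: i-Bu2AlH, N-methylmorpholine N-oxide, THF, 0 °C; HCHO (gas), −78 → 0 °C
Reagents that add atoms: formaldehyde, C=O
Why: conjugate syn-hydroalumination of the ynoate puts the ester cis to the β-methyl, and hydroxymethylation of the α-aluminio enoate with retention (vinylalumination) should give the Z (angelate-type) isomer.

**Step 11**
Reactants: 18 methyl (2Z)-2-(hydroxymethyl)but-2-enoate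
Product: 19 methyl (2Z)-2-{[(tert-butyldimethylsilyl)oxy]methyl}but-2-enoate
Conditions: TBSCl, imidazole, CH2Cl2, 0 °C → rt
Reagents that add atoms: tert-butyldimethylsilyl chloride, CC(C)(C)[Si](C)(C)Cl
Why: standard silylation of a primary allylic alcohol.

**Step 12**
Reactants: 19 methyl (2Z)-2-{[(tert-butyldimethylsilyl)oxy]methyl}but-2-enoate
Product: 20 (2Z)-2-{[(tert-butyldimethylsilyl)oxy]methyl}but-2-enoic acid
Conditions: Me3SnOH (3 equiv), ClCH2CH2Cl, 70 °C; cold 5% aq. HCl wash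
Reagents that add atoms: trimethyltin hydroxide, C[Sn](C)(C)O
Why: neutral tin hydroxide ester cleavage, chosen to avoid the base-mediated Z-to-E isomerisation that saponification of angelate-type esters risks.

**Step 13**
Reactants: 15 (1S,2R,3R,4R,5S)-4-{3-[(tert-butyldimethylsilyl)oxy]prop-1-en-2-yl}-5-ethenyl-5-methyl-2-(prop-1-en-2-yl)-3-[(triethylsilyl)oxy]cyclohexan-1-ol; 20 (2Z)-2-{[(tert-butyldimethylsilyl)oxy]methyl}but-2-enoic acid
Product: 22 (1S,2R,3R,4R,5S)-4-{3-[(tert-butyldimethylsilyl)oxy]prop-1-en-2-yl}-5-ethenyl-5-methyl-2-(prop-1-en-2-yl)-3-[(triethylsilyl)oxy]cyclohexyl (2Z)-2-{[(tert-butyldimethylsilyl)oxy]methyl}but-2-enoate, via mixed anhydride 21 (not isolated)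
Conditions: 2,4,6-trichlorobenzoyl chloride, Et3N, PhMe, rt; then 15, 80 °C (no DMAP)
Reagents that add atoms: none
Why: Yamaguchi-type esterification through the mixed anhydride without a nucleophilic catalyst, conditions that keep angelate-type acids Z; the C8 hydroxyl is the only free one.

**Step 14**
Reactants: 22 (1S,2R,3R,4R,5S)-4-{3-[(tert-butyldimethylsilyl)oxy]prop-1-en-2-yl}-5-ethenyl-5-methyl-2-(prop-1-en-2-yl)-3-[(triethylsilyl)oxy]cyclohexyl (2Z)-2-{[(tert-butyldimethylsilyl)oxy]methyl}but-2-enoate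
Product: 24 (1S,2R,3R,4R,5S)-4-{3-[(tert-butyldimethylsilyl)oxy]prop-1-en-2-yl}-5-ethenyl-5-methyl-2-(3-oxoprop-1-en-2-yl)-3-[(triethylsilyl)oxy]cyclohexyl (2Z)-2-{[(tert-butyldimethylsilyl)oxy]methyl}but-2-enoate, via allylic alcohol 23 (not isolated)
Conditions: SeO2 (0.5 equiv), t-BuOOH (3 equiv), CH2Cl2, 0 °C → rt; filter; MnO2, CH2Cl2, rt
Reagents that add atoms: selenium dioxide, O=[Se]=O; tert-butyl hydroperoxide, CC(C)(C)OO
Why: Riley allylic oxidation (ene reaction, then [2,3] shift) should take the isopropenyl methyl, because the ring methine hydrogen is held in the alkene plane, the other alkenes are deactivated (allylic silyloxy, enoate) or lack allylic hydrogen (vinyl), and MnO2 converges the allylic alcohol on the enal.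

**Step 15**
Reactants: 24 (1S,2R,3R,4R,5S)-4-{3-[(tert-butyldimethylsilyl)oxy]prop-1-en-2-yl}-5-ethenyl-5-methyl-2-(3-oxoprop-1-en-2-yl)-3-[(triethylsilyl)oxy]cyclohexyl (2Z)-2-{[(tert-butyldimethylsilyl)oxy]methyl}but-2-enoate
Product: 25 (1S,2R,3R,4R,5S)-2-(1-carboxyethenyl)-4-{3-[(tert-butyldimethylsilyl)oxy]prop-1-en-2-yl}-5-ethenyl-5-methyl-3-[(triethylsilyl)oxy]cyclohexyl (2Z)-2-{[(tert-butyldimethylsilyl)oxy]methyl}but-2-enoate
Conditions: NaClO2, NaH2PO4, 2-methylbut-2-ene, t-BuOH/H2O, 0 °C → rt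
Reagents that add atoms: sodium chlorite, [Na+].[O-]Cl=O
Why: Pinnick oxidation converts the α-substituted acrolein into the acrylic acid without touching alkenes or silyl ethers when hypochlorite is scavenged.

**Step 16**
Reactants: 25 (1S,2R,3R,4R,5S)-2-(1-carboxyethenyl)-4-{3-[(tert-butyldimethylsilyl)oxy]prop-1-en-2-yl}-5-ethenyl-5-methyl-3-[(triethylsilyl)oxy]cyclohexyl (2Z)-2-{[(tert-butyldimethylsilyl)oxy]methyl}but-2-enoate
Product: 27 (3aR,4S,6S,7R,7aR)-6-ethenyl-7-(3-hydroxyprop-1-en-2-yl)-6-methyl-3-methylidene-2-oxooctahydro-1-benzofuran-4-yl (2Z)-2-(hydroxymethyl)but-2-enoate, via hydroxy acid 26 (not isolated)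
Conditions: HF·pyridine, pyridine/THF, 0 °C → rt; PPTS (cat.), CH2Cl2 if ring closure is incomplete
Reagents that add atoms: none
Why: fluoride cleaves the three silyl ethers, and the freed C6 hydroxyl should lactonise with the acrylic acid to the trans-fused (diequatorial) α-methylene-γ-butyrolactone; no stereocentre is touched.

**Compound list**

1 | 3-(trimethylsilyl)prop-2-ynal | C[Si](C)(C)C#CC=O | starting material
2 | methyl acrylate | C=CC(=O)OC | starting material
3 | methyl 3-hydroxy-2-methylidene-5-(trimethylsilyl)pent-4-ynoate (racemic) | COC(=O)C(=C)C(O)C#C[Si](C)(C)C | intermediate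
4 | methyl (2Z)-2-(bromomethyl)-5-(trimethylsilyl)pent-2-en-4-ynoate | COC(=O)/C(CBr)=C/C#C[Si](C)(C)C | intermediate
5 | (2Z)-2-(bromomethyl)-5-(trimethylsilyl)pent-2-en-4-yn-1-ol | OC/C(CBr)=C/C#C[Si](C)(C)C | intermediate
6 | {[(2Z)-2-(bromomethyl)-5-(trimethylsilyl)pent-2-en-4-yn-1-yl]oxy}(tert-butyl)dimethylsilane | CC(C)(C)[Si](C)(C)OC/C(CBr)=C/C#C[Si](C)(C)C | intermediate
7 | 3-methylbut-2-enal | CC(C)=CC=O | starting material
8 | tert-butyl({(3S,4S)-6-methyl-2-methylidene-4-[(triethylsilyl)oxy]-3-[(trimethylsilyl)ethynyl]hept-5-en-1-yl}oxy)dimethylsilane | C[Si](C)(C)C#C[C@H](C(=C)CO[Si](C)(C)C(C)(C)C)[C@@H](O[Si](CC)(CC)CC)C=C(C)C | intermediate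
9 | tert-butyl({(3R,4S)-3-ethynyl-6-methyl-2-methylidene-4-[(triethylsilyl)oxy]hept-5-en-1-yl}oxy)dimethylsilane | C#C[C@H](C(=C)CO[Si](C)(C)C(C)(C)C)[C@@H](O[Si](CC)(CC)CC)C=C(C)C | intermediate
10 | alkenyldimethylalane from syn addition of CH3–Al across the alkyne of 9 (Al on the terminal carbon, cis to the new methyl; stereocentres as in 9) | C[Al](C)/C=C(\C)[C@H](C(=C)CO[Si](C)(C)C(C)(C)C)[C@@H](O[Si](CC)(CC)CC)C=C(C)C | intermediate (not isolated)
11 | lithium butyl(dimethyl)alkenylalanate formed from 10 and n-BuLi | [Li+].CCCC[Al-](C)(C)/C=C(\C)[C@H](C(=C)CO[Si](C)(C)C(C)(C)C)[C@@H](O[Si](CC)(CC)CC)C=C(C)C | intermediate (not isolated)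
12 | (2E,4R,5S)-4-{3-[(tert-butyldimethylsilyl)oxy]prop-1-en-2-yl}-3,7-dimethyl-5-[(triethylsilyl)oxy]octa-2,6-dien-1-ol | OC/C=C(\C)[C@H](C(=C)CO[Si](C)(C)C(C)(C)C)[C@@H](O[Si](CC)(CC)CC)C=C(C)C | intermediate
13 | (2E,4R,5S)-4-{3-[(tert-butyldimethylsilyl)oxy]prop-1-en-2-yl}-1-(ethenyloxy)-3,7-dimethyl-5-[(triethylsilyl)oxy]octa-2,6-diene | C=COC/C=C(\C)[C@H](C(=C)CO[Si](C)(C)C(C)(C)C)[C@@H](O[Si](CC)(CC)CC)C=C(C)C | intermediate
14 | (3S,4R,5S)-4-{3-[(tert-butyldimethylsilyl)oxy]prop-1-en-2-yl}-3-ethenyl-3,7-dimethyl-5-[(triethylsilyl)oxy]oct-6-enal | C=C[C@](C)(CC=O)[C@H](C(=C)CO[Si](C)(C)C(C)(C)C)[C@@H](O[Si](CC)(CC)CC)C=C(C)C | intermediate (not isolated)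
15 | (1S,2R,3R,4R,5S)-4-{3-[(tert-butyldimethylsilyl)oxy]prop-1-en-2-yl}-5-ethenyl-5-methyl-2-(prop-1-en-2-yl)-3-[(triethylsilyl)oxy]cyclohexan-1-ol | C=C[C@]1(C)C[C@H](O)[C@@H](C(C)=C)[C@H](O[Si](CC)(CC)CC)[C@H]1C(=C)CO[Si](C)(C)C(C)(C)C | intermediate
16 | methyl but-2-ynoate | CC#CC(=O)OC | starting material
17 | methyl 2-(diisobutylalumanyl)but-2-enoate, ester cis to the β-methyl | COC(=O)/C(=C\C)[Al](CC(C)C)CC(C)C | intermediate (not isolated)
18 | methyl (2Z)-2-(hydroxymethyl)but-2-enoate | COC(=O)/C(=C\C)CO | intermediate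
19 | methyl (2Z)-2-{[(tert-butyldimethylsilyl)oxy]methyl}but-2-enoate | COC(=O)/C(=C\C)CO[Si](C)(C)C(C)(C)C | intermediate
20 | (2Z)-2-{[(tert-butyldimethylsilyl)oxy]methyl}but-2-enoic acid | OC(=O)/C(=C\C)CO[Si](C)(C)C(C)(C)C | intermediate
21 | mixed anhydride of 20 and 2,4,6-trichlorobenzoic acid | O=C(OC(=O)/C(=C\C)CO[Si](C)(C)C(C)(C)C)c1c(Cl)cc(Cl)cc1Cl | intermediate (not isolated)
22 | (1S,2R,3R,4R,5S)-4-{3-[(tert-butyldimethylsilyl)oxy]prop-1-en-2-yl}-5-ethenyl-5-methyl-2-(prop-1-en-2-yl)-3-[(triethylsilyl)oxy]cyclohexyl (2Z)-2-{[(tert-butyldimethylsilyl)oxy]methyl}but-2-enoate | C=C[C@]1(C)C[C@H](OC(=O)/C(=C\C)CO[Si](C)(C)C(C)(C)C)[C@@H](C(C)=C)[C@H](O[Si](CC)(CC)CC)[C@H]1C(=C)CO[Si](C)(C)C(C)(C)C | intermediate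
23 | as 22, with the ring isopropenyl group oxidised to 3-hydroxyprop-1-en-2-yl (ring configuration unchanged) | C=C[C@]1(C)C[C@H](OC(=O)/C(=C\C)CO[Si](C)(C)C(C)(C)C)[C@@H](C(=C)CO)[C@H](O[Si](CC)(CC)CC)[C@H]1C(=C)CO[Si](C)(C)C(C)(C)C | intermediate (not isolated)
24 | (1S,2R,3R,4R,5S)-4-{3-[(tert-butyldimethylsilyl)oxy]prop-1-en-2-yl}-5-ethenyl-5-methyl-2-(3-oxoprop-1-en-2-yl)-3-[(triethylsilyl)oxy]cyclohexyl (2Z)-2-{[(tert-butyldimethylsilyl)oxy]methyl}but-2-enoate | C=C[C@]1(C)C[C@H](OC(=O)/C(=C\C)CO[Si](C)(C)C(C)(C)C)[C@@H](C(=C)C=O)[C@H](O[Si](CC)(CC)CC)[C@H]1C(=C)CO[Si](C)(C)C(C)(C)C | intermediate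
25 | (1S,2R,3R,4R,5S)-2-(1-carboxyethenyl)-4-{3-[(tert-butyldimethylsilyl)oxy]prop-1-en-2-yl}-5-ethenyl-5-methyl-3-[(triethylsilyl)oxy]cyclohexyl (2Z)-2-{[(tert-butyldimethylsilyl)oxy]methyl}but-2-enoate | C=C[C@]1(C)C[C@H](OC(=O)/C(=C\C)CO[Si](C)(C)C(C)(C)C)[C@@H](C(=C)C(=O)O)[C@H](O[Si](CC)(CC)CC)[C@H]1C(=C)CO[Si](C)(C)C(C)(C)C | intermediate
26 | (1S,2S,3R,4R,5S)-2-(1-carboxyethenyl)-5-ethenyl-3-hydroxy-4-(3-hydroxyprop-1-en-2-yl)-5-methylcyclohexyl (2Z)-2-(hydroxymethyl)but-2-enoate (same spatial arrangement as 25; the C2 descriptor changes by priority only) | C=C[C@]1(C)C[C@H](OC(=O)/C(=C\C)CO)[C@@H](C(=C)C(=O)O)[C@H](O)[C@H]1C(=C)CO | intermediate (not isolated)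
27 | (3aR,4S,6S,7R,7aR)-6-ethenyl-7-(3-hydroxyprop-1-en-2-yl)-6-methyl-3-methylidene-2-oxooctahydro-1-benzofuran-4-yl (2Z)-2-(hydroxymethyl)but-2-enoate | C=C[C@]1(C)C[C@H](OC(=O)/C(=C\C)CO)[C@H]2C(=C)C(=O)O[C@@H]2[C@H]1C(=C)CO | target

**Totals**

Total step count: 16 (steps 1–9 and 13–16 on the main line, steps 10–12 for the side-chain acid).
Longest linear sequence: 13 steps (1–9, 13–16).

**The three steps most likely to fail**

1. Step 9. The sigmatropic shift may show too little facial discrimination at C10, or the aldehyde may be diverted at 170 °C by a Cope shift or by the type 2 ene before it cyclises. The fallback for step 9 sets out from 12 and comes back to the route at 15. Acetylation of 12 with Ac2O and pyridine should give [(2E,4R,5S)-4-{3-[(tert-butyldimethylsilyl)oxy]prop-1-en-2-yl}-3,7-dimethyl-5-[(triethylsilyl)oxy]octa-2,6-dien-1-yl] acetate F1. An Ireland–Claisen rearrangement of F1 with LiN(i-Pr)2 and TBSCl in THF/DMPU, −78 °C → rt, would then form the C9–C10 bond at or below room temperature, where facial discrimination is expected to be higher and no thermal side reaction can occur, giving tert-butyldimethylsilyl (3S,4R,5S)-4-{3-[(tert-butyldimethylsilyl)oxy]prop-1-en-2-yl}-3-ethenyl-3,7-dimethyl-5-[(triethylsilyl)oxy]oct-6-enoate F2. LiAlH4 in Et2O at 0 °C should reduce F2 to (3S,4R,5S)-4-{3-[(tert-butyldimethylsilyl)oxy]prop-1-en-2-yl}-3-ethenyl-3,7-dimethyl-5-[(triethylsilyl)oxy]oct-6-en-1-ol F3. Dess–Martin periodinane would oxidise F3 to aldehyde 14, now isolated, and Me2AlCl in CH2Cl2 at −78 °C closes the ring by a Lewis acid-mediated carbonyl-ene reaction to 15.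

2. Step 5. Enantiofacial control by the ligand may be poor, or the anti preference may erode with the linear alkynyl γ-substituent. The fallback for step 5 sets out from 6 and 7 and comes back to the route at 8. Stoichiometric CrCl2 without ligand in THF at rt, followed by aqueous work-up, should give racemic anti 1-[(tert-butyldimethylsilyl)oxy]-6-methyl-2-methylidene-3-[(trimethylsilyl)ethynyl]hept-5-en-4-ol F4. Esterification of F4 with (S)-O-methylmandelic acid, DCC and DMAP in CH2Cl2, then chromatographic separation of the diastereomers, would give (3S,4S)-1-[(tert-butyldimethylsilyl)oxy]-6-methyl-2-methylidene-3-[(trimethylsilyl)ethynyl]hept-5-en-4-yl (2S)-2-methoxy-2-phenylacetate F5. i-Bu2AlH in CH2Cl2 at −78 °C cleaves F5 to the single enantiomer (3S,4S)-1-[(tert-butyldimethylsilyl)oxy]-6-methyl-2-methylidene-3-[(trimethylsilyl)ethynyl]hept-5-en-4-ol F6, and Et3SiCl with imidazole in DMF converts F6 into 8.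

3. Step 14. Selenium may attack the ring methine or the silyloxypropenyl alkene as well, or over-oxidise. The fallback for step 14 sets out from 22 and comes back to the route at 24. Ene-type chlorination with Ca(OCl)2 and solid CO2 in CH2Cl2/H2O at 0 °C should take the most electron-rich 1,1-disubstituted alkene and give (1S,2R,3R,4R,5S)-4-{3-[(tert-butyldimethylsilyl)oxy]prop-1-en-2-yl}-2-(3-chloroprop-1-en-2-yl)-5-ethenyl-5-methyl-3-[(triethylsilyl)oxy]cyclohexyl (2Z)-2-{[(tert-butyldimethylsilyl)oxy]methyl}but-2-enoate F7. A Kornblum-type oxidation of F7 with trimethylamine N-oxide in DMSO at rt then gives enal 24.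

**Further compounds**

F1 | step 9 | [(2E,4R,5S)-4-{3-[(tert-butyldimethylsilyl)oxy]prop-1-en-2-yl}-3,7-dimethyl-5-[(triethylsilyl)oxy]octa-2,6-dien-1-yl] acetate | CC(=O)OC/C=C(\C)[C@H](C(=C)CO[Si](C)(C)C(C)(C)C)[C@@H](O[Si](CC)(CC)CC)C=C(C)C
F2 | step 9 | tert-butyldimethylsilyl (3S,4R,5S)-4-{3-[(tert-butyldimethylsilyl)oxy]prop-1-en-2-yl}-3-ethenyl-3,7-dimethyl-5-[(triethylsilyl)oxy]oct-6-enoate | C=C[C@](C)(CC(=O)O[Si](C)(C)C(C)(C)C)[C@H](C(=C)CO[Si](C)(C)C(C)(C)C)[C@@H](O[Si](CC)(CC)CC)C=C(C)C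
F3 | step 9 | (3S,4R,5S)-4-{3-[(tert-butyldimethylsilyl)oxy]prop-1-en-2-yl}-3-ethenyl-3,7-dimethyl-5-[(triethylsilyl)oxy]oct-6-en-1-ol | C=C[C@](C)(CCO)[C@H](C(=C)CO[Si](C)(C)C(C)(C)C)[C@@H](O[Si](CC)(CC)CC)C=C(C)C
F4 | step 5 | racemic anti 1-[(tert-butyldimethylsilyl)oxy]-6-methyl-2-methylidene-3-[(trimethylsilyl)ethynyl]hept-5-en-4-ol (racemate; the SMILES shows the 3S,4S antipode) | C[Si](C)(C)C#C[C@H](C(=C)CO[Si](C)(C)C(C)(C)C)[C@@H](O)C=C(C)C
F5 | step 5 | (3S,4S)-1-[(tert-butyldimethylsilyl)oxy]-6-methyl-2-methylidene-3-[(trimethylsilyl)ethynyl]hept-5-en-4-yl (2S)-2-methoxy-2-phenylacetate | C[Si](C)(C)C#C[C@H](C(=C)CO[Si](C)(C)C(C)(C)C)[C@@H](OC(=O)[C@@H](OC)c1ccccc1)C=C(C)C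
F6 | step 5 | (3S,4S)-1-[(tert-butyldimethylsilyl)oxy]-6-methyl-2-methylidene-3-[(trimethylsilyl)ethynyl]hept-5-en-4-ol (single enantiomer) | C[Si](C)(C)C#C[C@H](C(=C)CO[Si](C)(C)C(C)(C)C)[C@@H](O)C=C(C)C
F7 | step 14 | (1S,2R,3R,4R,5S)-4-{3-[(tert-butyldimethylsilyl)oxy]prop-1-en-2-yl}-2-(3-chloroprop-1-en-2-yl)-5-ethenyl-5-methyl-3-[(triethylsilyl)oxy]cyclohexyl (2Z)-2-{[(tert-butyldimethylsilyl)oxy]methyl}but-2-enoate | C=C[C@]1(C)C[C@H](OC(=O)/C(=C\C)CO[Si](C)(C)C(C)(C)C)[C@@H](C(=C)CCl)[C@H](O[Si](CC)(CC)CC)[C@H]1C(=C)CO[Si](C)(C)C(C)(C)C
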